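Cuts, in retrosynthetic order: the two silyl ethers; the carbinol C–H (ketone reduction); then, in one operation, both ring C–C bonds that flank the CH2–C(O) unit of the three-carbon bridge together with the lactone C–O bond; then the ether C–O bond. This leaves a nerol-derived epoxy alcohol, an α-diazo ester and acetonitrile.
Enabling feature: in the 1,4-dioxan-2-one ring (lactone O, C=O, α-carbon, ether O, CH, C–CH3) the enolisable α-carbon that carries the ether oxygen lies 1,4 across the ring from the methyl-bearing carbon; in the precursor that carbon is the fully substituted carbon of a 2-methyloxirane whose unsubstituted CH2 is electrophilic. Acetonitrile, nucleophilic at CH2 and electrophilic at C≡N, spans the two positions and closes the oxepane and seven-membered lactone rings of the 6,8-dioxabicyclo[3.2.2]nonan-7-one.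
Forward order: nerol → silyl ether → (S)-epoxide → allylic alcohol → erythro epoxy alcohol; Wittig → ester → diazo ester; O–H insertion joins the halves; the cascade opens the epoxide, closes the dioxanone, then closes the bicycle; ketone reduction; desilylation.
Stereochemistry: both Z olefins come from nerol and from a Wittig reaction with an α-silyloxy ketone; the ring CH–O carbon from Shi epoxidation; the methyl-bearing carbon from matched Sharpless epoxidation; the bridgehead quaternary carbon from ring constraint in the cascade; the secondary carbinol from CBS reduction.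

Key step: step 9

Remark: TBS = tert-butyldimethylsilyl, TBSO = tert-butyldimethylsilyloxy; the ester α-carbon that carries the ether oxygen after step 8 is carried as both epimers, because step 9 planarises it.

Step 1
Reactants: 1 nerol ((2Z)-3,7-dimethylocta-2,6-dien-1-ol)
Product: 2 neryl TBS ether (tert-butyl{[(2Z)-3,7-dimethylocta-2,6-dien-1-yl]oxy}dimethylsilane)
Conditions: TBSCl, imidazole, CH2Cl2, 0 to 25 °C
Reagents that add atoms: tert-butyldimethylsilyl chloride, CC(C)(C)[Si](C)(C)Cl
Why: Imidazole-promoted silyl ether formation masks the primary allylic hydroxyl against the bases and oxidants used later; no stereocentre is formed.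

Step 2
Reactants: 2 neryl TBS ether
Product: 3 (3S)-3-[(3Z)-5-(TBSO)-3-methylpent-3-en-1-yl]-2,2-dimethyloxirane
Conditions: ent-Shi ketone (the L-fructose-derived ketone, 0.3 equiv), KHSO5, K2CO3, Bu4NHSO4, MeCN–dimethoxymethane–aq. Na2B4O7 buffer, 0 °C
Reagents that add atoms: potassium peroxymonosulfate (KHSO5), [K+].[O-]S(=O)(=O)OO
Why: In this Shi epoxidation the chiral dioxirane should attack the more electron-rich, less encumbered distal olefin (the proximal one is deactivated and shielded by the allylic silyloxy group) through the spiro transition state, the enantiomeric ketone being used to give the (S)-configured epoxide carbon that becomes the ring CH–O carbon.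

Step 3
Reactants: 3 (S)-epoxide
Product: 4 (3S,6Z)-8-(TBSO)-2,6-dimethylocta-1,6-dien-3-ol
Conditions: Et2AlCl, lithium 2,2,6,6-tetramethylpiperidide (LiTMP), toluene, 0 °C (Et2Al(TMP) formed in the flask)
Reagents that add atoms: none
Why: In this base-promoted epoxide-to-allylic-alcohol isomerisation the bulky aluminium amide binds the epoxide oxygen and removes a proton from a geminal methyl group in a syn elimination, so the tertiary C–O bond breaks while the C–O bond at the stereocentre is untouched and its configuration is retained.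

Step 4
Reactants: 4 (S)-allylic alcohol
Product: 5 (1S,4Z)-6-(TBSO)-4-methyl-1-[(2R)-2-methyloxiran-2-yl]hex-4-en-1-ol (erythro epoxy alcohol)
Conditions: Ti(OiPr)4 (0.2 equiv), L-(+)-diisopropyl tartrate (0.24 equiv), t-BuOOH, 4 Å molecular sieves, CH2Cl2, −20 °C
Reagents that add atoms: tert-butyl hydroperoxide, CC(C)(C)OO
Why: Sharpless asymmetric epoxidation in the matched sense (the (S)-carbinol is the fast-reacting enantiomer with L-(+)-tartrate) should give the erythro epoxy alcohol, setting the (R)-configured methyl-bearing carbon and raising the enantiomeric purity, while the other olefin has no free allylic hydroxyl and is left alone.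

Step 5
Reactants: 6 tert-butyl 5-bromopentanoate; 7 triphenylphosphine
Product: 8 (5-tert-butoxy-5-oxopentyl)triphenylphosphonium bromide
Conditions: MeCN, 80 °C
Reagents that add atoms: none
Why: SN2 quaternisation of the phosphine by the primary bromide gives the phosphonium salt, the tert-butyl ester being inert under these neutral conditions.

Step 6
Reactants: 8 phosphonium bromide; 9 1-(TBSO)propan-2-one
Product: 11 tert-butyl (5Z)-7-(TBSO)-6-methylhept-5-enoate, via phosphonium ylide 10 (not isolated)
Conditions: NaN(SiMe3)2, THF, 0 °C; then 9, −78 to 25 °C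
Reagents that add atoms: none
Why: Wittig olefination of a non-stabilised ylide with an α-silyloxy methyl ketone should give the Z-trisubstituted olefin (CH2OTBS cis to the chain) needed for the right-hand side chain, and the ester survives because the phosphonium α-position is far more acidic than the ester α-position.

Step 7
Reactants: 11 tert-butyl (5Z)-7-(TBSO)-6-methylhept-5-enoate
Product: 13 tert-butyl (5Z)-7-(TBSO)-2-diazo-6-methylhept-5-enoate, via trifluoroacetyl ester 12 (not isolated)
Conditions: LiN(SiMe3)2, THF, −78 °C; CF3CO2CH2CF3; then MeSO2N3, Et3N, H2O, MeCN, 25 °C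
Reagents that add atoms: 2,2,2-trifluoroethyl trifluoroacetate, O=C(OCC(F)(F)F)C(F)(F)F (atoms carried only by 12); methanesulfonyl azide, CS(=O)(=O)N=[N+]=[N-]
Why: In this deacylative (Regitz-type) diazo transfer, Claisen trifluoroacetylation of the ester enolate activates the α-carbon and the sulfonyl azide then transfers N2 with loss of the trifluoroacetyl group.

Step 8
Reactants: 5 erythro epoxy alcohol; 13 diazo ester
Product: 14 tert-butyl (5Z)-7-(TBSO)-6-methyl-2-{[(1S,4Z)-6-(TBSO)-4-methyl-1-[(2R)-2-methyloxiran-2-yl]hex-4-en-1-yl]oxy}hept-5-enoate (both C2 epimers)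
Conditions: Rh2(O2CCPh3)4 (1 mol %), CH2Cl2, −40 to 0 °C, slow addition of 13
Reagents that add atoms: none
Why: In this rhodium-carbenoid O–H insertion the carbenoid is captured by the hindered secondary hydroxyl through an oxonium ylide, the bulky triphenylacetate ligands and low temperature disfavouring the competing 1,2-hydride shift; the new ether carbon forms as both epimers, which is harmless because step 9 planarises it.

Step 9
Reactants: 14 epoxy ether ester
Product: 17 (1R,5R,9S)-1-[(3Z)-5-(TBSO)-4-methylpent-3-en-1-yl]-9-[(3Z)-5-(TBSO)-3-methylpent-3-en-1-yl]-5-methyl-6,8-dioxabicyclo[3.2.2]nonane-2,7-dione, via dioxanone nitrile 15 (not isolated), via bicyclic ketimine 16 (not isolated)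
Conditions: MeCN, n-BuLi, THF, −78 °C; 14, −78 to 25 °C; LiN(SiMe3)2, 0 to 40 °C; AcOH, H2O, THF, 25 °C
Reagents that add atoms: acetonitrile, CC#N; water, O
Why: Lithioacetonitrile should open the 2,2-disubstituted epoxide of 14 by SN2 attack at its unsubstituted CH2 (first C–C bond, the tertiary C–O bond and its stereocentre untouched), the freed tertiary alkoxide then displaces tert-butoxide from the ester to give dioxanone 15, LiN(SiMe3)2 deprotonates the lactone α-carbon, and the enolate adds to the pendant nitrile (second C–C bond) to give the N-lithio form of ketimine 16, which aqueous acetic acid hydrolyses to ketone 17. The closest known reaction types are the opening of epoxides by nitrile-stabilised carbanions followed by lactonisation, and the Thorpe–Ziegler (ester enolate–nitrile) cyclisation. Ring by ring, the 1,4-dioxan-2-one closes 6-exo-trig, and the oxepane and seven-membered lactone rings of the bicyclo[3.2.2] core close together in one 7-exo-dig event across the 1,4-positions of the dioxanone boat. The only new stereocentre, the quaternary bridgehead carbon, is controlled by the methyl-bearing ring carbon: the cyanoethyl arm can reach the planar enolate only from the face on which it is held, so both epimers of 14 converge on one configuration. The step needs carbanion attack at the epoxide and not at the ester (secured by the hindered tert-butyl ester), lactonisation before C–C closure (secured by adding the amide base only after the alkoxide has cyclised), and enolisation at the lactone and not next to the nitrile (secured by the higher acidity of the α-alkoxy lactone C–H over the alkyl nitrile α-C–H toward the hindered amide base).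

Step 10
Reactants: 17 bicyclic keto lactone
Product: 18 (1R,2S,5R,9S)-2-hydroxy-1-[(3Z)-5-(TBSO)-4-methylpent-3-en-1-yl]-9-[(3Z)-5-(TBSO)-3-methylpent-3-en-1-yl]-5-methyl-6,8-dioxabicyclo[3.2.2]nonan-7-one
Conditions: (R)-2-methyl-CBS-oxazaborolidine (0.3 equiv), catecholborane, toluene, −78 to −40 °C
Reagents that add atoms: none
Why: In this Corey–Bakshi–Shibata reduction the (R)-oxazaborolidine should bind the ketone lone pair anti to the quaternary bridgehead carbon (the large group) and deliver hydride to the face that gives the (S)-carbinol, hydroxyl syn to the lactone bridge, by reagent control, while catecholborane leaves the lactone and the trisubstituted olefins alone at low temperature.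

Step 11
Reactants: 18 bis-TBS hydroxy lactone
Product: 19 (1R,2S,5R,9S)-2-hydroxy-1-[(3Z)-5-hydroxy-4-methylpent-3-en-1-yl]-9-[(3Z)-5-hydroxy-3-methylpent-3-en-1-yl]-5-methyl-6,8-dioxabicyclo[3.2.2]nonan-7-one (target)
Conditions: HF·pyridine, pyridine, THF, 0 to 25 °C
Reagents that add atoms: none
Why: Fluoride-mediated cleavage of both primary silyl ethers under buffered, non-basic conditions should free the two allylic alcohols without retro-aldol opening of the β-hydroxy lactone and without touching any stereocentre.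

Compound list
1 | nerol, (2Z)-3,7-dimethylocta-2,6-dien-1-ol | CC(C)=CCC/C(C)=C\CO | starting material
2 | neryl TBS ether | CC(C)=CCC/C(C)=C\CO[Si](C)(C)C(C)(C)C | intermediate
3 | (3S)-3-[(3Z)-5-(TBSO)-3-methylpent-3-en-1-yl]-2,2-dimethyloxirane | CC1(C)O[C@H]1CC/C(C)=C\CO[Si](C)(C)C(C)(C)C | intermediate
4 | (3S,6Z)-8-(TBSO)-2,6-dimethylocta-1,6-dien-3-ol | O[C@@H](CC/C(C)=C\CO[Si](C)(C)C(C)(C)C)C(C)=C | intermediate
5 | (1S,4Z)-6-(TBSO)-4-methyl-1-[(2R)-2-methyloxiran-2-yl]hex-4-en-1-ol | O[C@@H](CC/C(C)=C\CO[Si](C)(C)C(C)(C)C)[C@@]1(C)CO1 | intermediate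
6 | tert-butyl 5-bromopentanoate | BrCCCCC(=O)OC(C)(C)C | starting material
7 | triphenylphosphine | c1ccc(cc1)P(c1ccccc1)c1ccccc1 | starting material
8 | (5-tert-butoxy-5-oxopentyl)triphenylphosphonium bromide | CC(C)(C)OC(=O)CCCC[P+](c1ccccc1)(c1ccccc1)c1ccccc1.[Br-] | intermediate
9 | 1-(TBSO)propan-2-one | CC(=O)CO[Si](C)(C)C(C)(C)C | starting material
10 | tert-butyl 5-(triphenyl-λ5-phosphanylidene)pentanoate (ylide, not isolated) | CC(C)(C)OC(=O)CCCC=P(c1ccccc1)(c1ccccc1)c1ccccc1 | intermediate
11 | tert-butyl (5Z)-7-(TBSO)-6-methylhept-5-enoate | C/C(=C/CCCC(=O)OC(C)(C)C)CO[Si](C)(C)C(C)(C)C | intermediate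
12 | tert-butyl (5Z)-7-(TBSO)-6-methyl-2-(trifluoroacetyl)hept-5-enoate (not isolated) | C/C(=C/CCC(C(=O)C(F)(F)F)C(=O)OC(C)(C)C)CO[Si](C)(C)C(C)(C)C | intermediate
13 | tert-butyl (5Z)-7-(TBSO)-2-diazo-6-methylhept-5-enoate | C/C(=C/CCC(=[N+]=[N-])C(=O)OC(C)(C)C)CO[Si](C)(C)C(C)(C)C | intermediate
14 | tert-butyl (5Z)-7-(TBSO)-6-methyl-2-{[(1S,4Z)-6-(TBSO)-4-methyl-1-[(2R)-2-methyloxiran-2-yl]hex-4-en-1-yl]oxy}hept-5-enoate, both C2 epimers | C/C(=C/CCC(O[C@@H](CC/C(C)=C\CO[Si](C)(C)C(C)(C)C)[C@@]1(C)CO1)C(=O)OC(C)(C)C)CO[Si](C)(C)C(C)(C)C | intermediate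
15 | (5S,6R)-6-(2-cyanoethyl)-6-methyl-3-[(3Z)-5-(TBSO)-4-methylpent-3-en-1-yl]-5-[(3Z)-5-(TBSO)-3-methylpent-3-en-1-yl]-1,4-dioxan-2-one, both C3 epimers (not isolated) | C/C(=C/CCC1O[C@@H](CC/C(C)=C\CO[Si](C)(C)C(C)(C)C)[C@@](C)(CCC#N)OC1=O)CO[Si](C)(C)C(C)(C)C | intermediate
16 | (1R,5R,9S)-2-imino-1-[(3Z)-5-(TBSO)-4-methylpent-3-en-1-yl]-9-[(3Z)-5-(TBSO)-3-methylpent-3-en-1-yl]-5-methyl-6,8-dioxabicyclo[3.2.2]nonan-7-one (not isolated) | C/C(=C/CC[C@@]12O[C@@H](CC/C(C)=C\CO[Si](C)(C)C(C)(C)C)[C@@](C)(CCC1=N)OC2=O)CO[Si](C)(C)C(C)(C)C | intermediate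
17 | (1R,5R,9S)-1-[(3Z)-5-(TBSO)-4-methylpent-3-en-1-yl]-9-[(3Z)-5-(TBSO)-3-methylpent-3-en-1-yl]-5-methyl-6,8-dioxabicyclo[3.2.2]nonane-2,7-dione | C/C(=C/CC[C@@]12O[C@@H](CC/C(C)=C\CO[Si](C)(C)C(C)(C)C)[C@@](C)(CCC1=O)OC2=O)CO[Si](C)(C)C(C)(C)C | intermediate
18 | (1R,2S,5R,9S)-2-hydroxy-1-[(3Z)-5-(TBSO)-4-methylpent-3-en-1-yl]-9-[(3Z)-5-(TBSO)-3-methylpent-3-en-1-yl]-5-methyl-6,8-dioxabicyclo[3.2.2]nonan-7-one | C/C(=C/CC[C@@]12O[C@@H](CC/C(C)=C\CO[Si](C)(C)C(C)(C)C)[C@@](C)(CC[C@@H]1O)OC2=O)CO[Si](C)(C)C(C)(C)C | intermediate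
19 | (1R,2S,5R,9S)-2-hydroxy-1-[(3Z)-5-hydroxy-4-methylpent-3-en-1-yl]-9-[(3Z)-5-hydroxy-3-methylpent-3-en-1-yl]-5-methyl-6,8-dioxabicyclo[3.2.2]nonan-7-one | C/C(=C/CC[C@@]12O[C@@H](CC/C(C)=C\CO)[C@@](C)(CC[C@@H]1O)OC2=O)CO | target

Total step count: 11. Longest linear sequence: 8 steps (steps 1 to 4 and 8 to 11).

Steps most likely to fail

1. Step 9. The cascade may stall after the epoxide opening, the tertiary alkoxide adding to the nitrile and resting as a cyclic imidate instead of lactonising. The enolate–nitrile closure may also be slow enough for the lactone carbonyl to be acylated by the nitrile-stabilised carbanion. The fallback sets out from 14 and comes back at 18, forming the two C–C bonds one after the other. Compound 14 is opened at the epoxide CH2 with (1,3-dioxolan-2-ylmethyl)magnesium bromide and catalytic CuI (THF, −30 to 25 °C), and the bromomagnesium alkoxide lactonises on warming to the dioxanone acetal F1. The acetal is cleaved with triethylsilyl triflate and 2,4,6-collidine (CH2Cl2, 0 °C) followed by water, leaving the silyl ethers intact, to give the dioxanone aldehyde F2. TiCl4 and Bu3N (CH2Cl2, −78 °C) then effect an intramolecular titanium-enolate aldol addition, in which the chelate between enolate oxygen and aldehyde oxygen should place the new hydroxyl syn to the lactone bridge. This gives 18 directly and bypasses 17 and step 10.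

2. Step 10. The facial bias of the bicyclic ketone may oppose the catalyst, so that reagent control is incomplete and a mixture of carbinol epimers results. The fallback sets out from 17 and comes back at 18. Substrate-controlled reduction with NaBH4 (MeOH–THF, −40 °C) is expected to deliver hydride from the face of the lactone bridge and give the 2-epi alcohol F3. Mitsunobu inversion with 4-nitrobenzoic acid, PPh3 and diisopropyl azodicarboxylate (toluene, 0 to 25 °C) gives the inverted 4-nitrobenzoate F4. Mild methanolysis (K2CO3, MeOH, 0 °C) then frees 18.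

3. Step 8. The 1,2-hydride shift of the α-alkyl carbenoid to the enoate may outrun insertion into the hindered hydroxyl of 5. The fallback sets out from 11 (used together with 5) and comes back at 14. The potassium enolate of 11 (KN(SiMe3)2, THF, −78 °C) is hydroxylated with 2-(phenylsulfonyl)-3-phenyloxaziridine to the α-hydroxy ester F5. Triflic anhydride and 2,6-lutidine (CH2Cl2, −78 °C) convert it into the α-triflyloxy ester F6. The sodium alkoxide of 5 (NaH, THF, formed and kept cold in this aprotic medium so that alkylation outruns epoxide migration) displaces the triflate in an SN2 reaction (−78 to −20 °C) to give 14.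

Further compounds
F1 | step 9 | (5S,6R)-6-[2-(1,3-dioxolan-2-yl)ethyl]-6-methyl-3-[(3Z)-5-(TBSO)-4-methylpent-3-en-1-yl]-5-[(3Z)-5-(TBSO)-3-methylpent-3-en-1-yl]-1,4-dioxan-2-one, both C3 epimers | C/C(=C/CCC1O[C@@H](CC/C(C)=C\CO[Si](C)(C)C(C)(C)C)[C@@](C)(CCC2OCCO2)OC1=O)CO[Si](C)(C)C(C)(C)C
F2 | step 9 | (5S,6R)-6-methyl-6-(3-oxopropyl)-3-[(3Z)-5-(TBSO)-4-methylpent-3-en-1-yl]-5-[(3Z)-5-(TBSO)-3-methylpent-3-en-1-yl]-1,4-dioxan-2-one, both C3 epimers | C/C(=C/CCC1O[C@@H](CC/C(C)=C\CO[Si](C)(C)C(C)(C)C)[C@@](C)(CCC=O)OC1=O)CO[Si](C)(C)C(C)(C)C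
F3 | step 10 | (1R,2R,5R,9S)-2-hydroxy-1-[(3Z)-5-(TBSO)-4-methylpent-3-en-1-yl]-9-[(3Z)-5-(TBSO)-3-methylpent-3-en-1-yl]-5-methyl-6,8-dioxabicyclo[3.2.2]nonan-7-one (2-epimer of 18) | C/C(=C/CC[C@@]12O[C@@H](CC/C(C)=C\CO[Si](C)(C)C(C)(C)C)[C@@](C)(CC[C@H]1O)OC2=O)CO[Si](C)(C)C(C)(C)C
F4 | step 10 | (1R,2S,5R,9S)-1-[(3Z)-5-(TBSO)-4-methylpent-3-en-1-yl]-9-[(3Z)-5-(TBSO)-3-methylpent-3-en-1-yl]-5-methyl-7-oxo-6,8-dioxabicyclo[3.2.2]nonan-2-yl 4-nitrobenzoate | C/C(=C/CC[C@@]12O[C@@H](CC/C(C)=C\CO[Si](C)(C)C(C)(C)C)[C@@](C)(CC[C@@H]1OC(=O)c3ccc(cc3)[N+](=O)[O-])OC2=O)CO[Si](C)(C)C(C)(C)C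
F5 | step 8 | tert-butyl (5Z)-7-(TBSO)-2-hydroxy-6-methylhept-5-enoate (racemic) | C/C(=C/CCC(O)C(=O)OC(C)(C)C)CO[Si](C)(C)C(C)(C)C
F6 | step 8 | tert-butyl (5Z)-7-(TBSO)-6-methyl-2-[(trifluoromethanesulfonyl)oxy]hept-5-enoate (racemic) | C/C(=C/CCC(OS(=O)(=O)C(F)(F)F)C(=O)OC(C)(C)C)CO[Si](C)(C)C(C)(C)C
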